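**Plan**

- Retrosynthesis: the four O–Me bonds are cut last. Ring A is then taken back to a tetrahydrobenzofuran-4-one (C5–C6 re-saturated). The five-membered ring O1–C2–C3–C3a–C7a is traced back (O1–C2 cut, C3a–C2 formed) to a cyclopropane C3a–C3–C2 spiro-fused to a cyclohexane-1,3-dione.
- Enabling feature: in ring A the ring oxygen on C7a and the hydroxyl on C4 flank C3a just as the two carbonyls of a cyclohexane-1,3-dione flank its C2, and C2 of the dihydrofuran carries a para-oxygenated aryl group. The precursor is therefore a donor–acceptor cyclopropane whose spiro-C–CH(aryl donor) bond is primed to open.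
- The cyclopropane is cut at C3–C3a and C3–C2 into an alkylidene dione (dione + 4-methoxybenzaldehyde) and a chiral 3,5-dimethoxybenzyl sulfonium ylide. The dione, with the arylethyl chain in place, comes from an enone and malonate.
- Forward: side chain and carbocycle (steps 1–2), alkylidene dione and sulfonium salt (3–4), cyclopropane (5), ring expansion (6), aromatisation of ring A (7), demethylation (8).
- Stereochemistry: C3 is set in step 5 by the chiral sulfide (ylide face, then SN2 inversion) and is not touched again. C2 is set in step 6, trans to the C3 aryl group, under thermodynamic control.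

Key step: step 6

Assumption: the (1R,4R,5R)-sulfide is taken to deliver its benzylide through the face that makes the sulfonium-bearing carbon of the betaine (R), the sense that corresponds to (R,R)-stilbene oxide in benzylidene transfer to benzaldehyde; if the opposite sense operates, the (1S,4S,5S)-sulfide is used and nothing else changes.

**Route**

Step 1
Reactants: 1 3-(4-methoxyphenyl)propanal; 2 1-(triphenyl-λ5-phosphanylidene)propan-2-one
Product: 3 (3E)-6-(4-methoxyphenyl)hex-3-en-2-one
Conditions: CH2Cl2, rt
Reagents that add atoms: none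
Why: Wittig olefination with the acetyl-stabilised ylide is selective for the aldehyde and should give the E-enone, whose geometry is of no consequence after step 2.

Step 2
Reactants: 3 (3E)-6-(4-methoxyphenyl)hex-3-en-2-one; 4 diethyl propanedioate
Product: 8 5-[2-(4-methoxyphenyl)ethyl]cyclohexane-1,3-dione, via Michael adduct 5 (not isolated), via cyclic keto ester 6 (not isolated), via keto acid 7 (not isolated)
Conditions: NaOEt, EtOH, reflux; then aq. NaOH, reflux; then HCl, reflux
Reagents that add atoms: none
Why: classical dimedone-type annulation, in which Michael addition of sodiomalonate to the enone is followed by intramolecular Claisen condensation of the methyl ketone enolate onto an ester, saponification and decarboxylation of the β-keto acid; the product is achiral.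

Step 3
Reactants: 8 5-[2-(4-methoxyphenyl)ethyl]cyclohexane-1,3-dione; 9 4-methoxybenzaldehyde
Product: 10 2-[(4-methoxyphenyl)methylidene]-5-[2-(4-methoxyphenyl)ethyl]cyclohexane-1,3-dione
Conditions: L-proline (20 mol %), 4 Å MS, CH2Cl2, 0 °C → rt; 9 in excess (3 equiv)
Reagents that add atoms: none
Why: Knoevenagel condensation under amine catalysis should give the doubly activated alkene, here stabilised by push–pull conjugation with the para-methoxy group, while the excess of aldehyde suppresses Michael addition of a second molecule of 8.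

Step 4
Reactants: 11 1-(bromomethyl)-3,5-dimethoxybenzene; 12 (1R,4R,5R)-4,7,7-trimethyl-6-thiabicyclo[3.2.1]octane (isothiocineole)
Product: 13 (1R,4R,5R)-6-[(3,5-dimethoxyphenyl)methyl]-4,7,7-trimethyl-6-thiabicyclo[3.2.1]octan-6-ium trifluoromethanesulfonate
Conditions: LiOTf, CH2Cl2/H2O, rt
Reagents that add atoms: lithium trifluoromethanesulfonate [Li+].[O-]S(=O)(=O)C(F)(F)F
Why: SN2 S-alkylation of the sulfide by the benzylic bromide with trapping of the sulfonium ion as its non-nucleophilic triflate; alkylation on the more accessible lone pair of sulfur should give a single sulfonium diastereomer.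

Step 5
Reactants: 13 (1R,4R,5R)-6-[(3,5-dimethoxyphenyl)methyl]-4,7,7-trimethyl-6-thiabicyclo[3.2.1]octan-6-ium trifluoromethanesulfonate; 10 2-[(4-methoxyphenyl)methylidene]-5-[2-(4-methoxyphenyl)ethyl]cyclohexane-1,3-dione
Product: 16 (1S,2S)-1-(3,5-dimethoxyphenyl)-2-(4-methoxyphenyl)-6-[2-(4-methoxyphenyl)ethyl]spiro[2.5]octane-4,8-dione (C6 epimer mixture; minor (1S,2R)-cis isomer carried along), via sulfonium ylide 14 (not isolated), via betaine 15 (not isolated)
Conditions: KHMDS (1.0 equiv), THF, −78 °C; then 10, −78 °C → rt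
Reagents that add atoms: none
Why: Corey–Chaykovsky-type cyclopropanation (Michael-initiated ring closure), in which the preformed chiral benzylide adds through one face of its ylide carbon to the alkylidene dione and the dionate carbon of betaine 15 displaces the sulfide in a 3-exo-tet SN2 step with inversion, so that the configuration of the 3,5-dimethoxybenzylic carbon (the later C3) is fixed by the sulfide, whereas the configuration of the 4-methoxybenzylic carbon (trans expected to predominate) does not matter because step 6 erases it; C- over O-closure of a cyclohexane-1,3-dionate onto a benzylic sulfonium centre has close precedent in spirocyclopropane syntheses from 1,3-diones and sulfonium salts.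

Step 6
Reactants: 16 (1S,2S)-1-(3,5-dimethoxyphenyl)-2-(4-methoxyphenyl)-6-[2-(4-methoxyphenyl)ethyl]spiro[2.5]octane-4,8-dione
Product: 18 (2S,3S)-3-(3,5-dimethoxyphenyl)-2-(4-methoxyphenyl)-6-[2-(4-methoxyphenyl)ethyl]-3,5,6,7-tetrahydro-1-benzofuran-4(2H)-one (C6 epimer mixture), via zwitterion 17 (not isolated)
Conditions: Sc(OTf)3 (10 mol %), CH2Cl2, 0 °C → rt
Reagents that add atoms: none
Why: Sc(III) binds a dione carbonyl of the donor–acceptor cyclopropane and the strained bond between the spiro carbon and the carbon bearing the para-methoxyphenyl donor heterolyses to zwitterion 17 (4-methoxybenzylic cation/1,3-dionate), which collapses by C–O bond formation: a Cloke–Wilson cyclopropyl ketone → 2,3-dihydrofuran rearrangement, closest in type to the acid-catalysed ring-opening cyclisation of cyclohexane-1,3-dione-2-spirocyclopropanes to tetrahydrobenzofuran-4-ones. The three-membered ring (spiro C → C3a, cyclopropane C1 → C3, cyclopropane C2 → C2) thereby grows by the two atoms of a C=O unit into the ring O1–C2–C3–C3a–C7a, closed in a 5-exo-trig mode (dionate oxygen onto the trigonal benzylic cation, whose quinoid C=C lies outside the new ring). C3 is not a new stereocentre: no bond to it breaks, so it keeps the configuration set in step 5. C2 is new and is set trans to the C3 aryl group by 1,2-induction from C3 in the ring closure and, because C2–O ionisation is reversible under the acid, by equilibration to the more stable trans isomer, so both cyclopropane diastereomers of 16 should converge on (2S,3S)-18. The step needs cleavage of the spiro-C–CH(4-methoxyphenyl) bond and not of the spiro-C–CH(3,5-dimethoxyphenyl) bond, which the para-methoxy resonance donor secures against two meta-methoxy groups that give no resonance stabilisation, and O- instead of C-recombination, which strain release secures. Attack by either dione oxygen gives the same compound apart from the configuration at C6, which disappears in step 7.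

Step 7
Reactants: 18 (2S,3S)-3-(3,5-dimethoxyphenyl)-2-(4-methoxyphenyl)-6-[2-(4-methoxyphenyl)ethyl]-3,5,6,7-tetrahydro-1-benzofuran-4(2H)-one
Product: 20 (2S,3S)-3-(3,5-dimethoxyphenyl)-2-(4-methoxyphenyl)-6-[2-(4-methoxyphenyl)ethyl]-2,3-dihydro-1-benzofuran-4-ol, via selenide 19 (not isolated)
Conditions: LDA, THF, −78 °C; PhSeCl; then H2O2, pyridine, CH2Cl2, 0 °C → rt
Reagents that add atoms: none
Why: kinetic α'-deprotonation of the vinylogous ester at C5, selenenylation and selenoxide syn-elimination towards C6 followed by enolisation should aromatise ring A, the known way from tetrahydrobenzofuran-4-ones to 4-hydroxybenzofurans; the dihydrofuran ring and both stereocentres are not involved and the C6 stereocentre disappears.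

Step 8
Reactants: 20 (2S,3S)-3-(3,5-dimethoxyphenyl)-2-(4-methoxyphenyl)-6-[2-(4-methoxyphenyl)ethyl]-2,3-dihydro-1-benzofuran-4-ol
Product: 21 5-[(2S,3S)-4-hydroxy-2-(4-hydroxyphenyl)-6-[2-(4-hydroxyphenyl)ethyl]-2,3-dihydro-1-benzofuran-3-yl]benzene-1,3-diol
Conditions: BBr3 (excess), CH2Cl2, −78 °C → rt; then MeOH/H2O
Reagents that add atoms: none
Why: Lewis-acid cleavage of the four aryl methyl ethers via aryloxydibromoboranes that are hydrolysed on work-up, a deprotection with precedent on trans-2,3-diaryl-2,3-dihydrobenzofurans of the resveratrol-oligomer class; any reversible C2–O ionisation would return the more stable trans isomer without touching C3.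

**Compound list**

1 | 3-(4-methoxyphenyl)propanal | COc1ccc(CCC=O)cc1 | starting material
2 | 1-(triphenyl-λ5-phosphanylidene)propan-2-one | CC(=O)C=P(c1ccccc1)(c1ccccc1)c1ccccc1 | starting material
3 | (3E)-6-(4-methoxyphenyl)hex-3-en-2-one | COc1ccc(CC/C=C/C(C)=O)cc1 | intermediate
4 | diethyl propanedioate (diethyl malonate) | CCOC(=O)CC(=O)OCC | starting material
5 | diethyl 2-[1-(4-methoxyphenyl)-5-oxohexan-3-yl]propanedioate (Michael adduct; racemic) | CCOC(=O)C(C(=O)OCC)C(CCc1ccc(OC)cc1)CC(C)=O | intermediate (not isolated)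
6 | ethyl 2-[2-(4-methoxyphenyl)ethyl]-4,6-dioxocyclohexane-1-carboxylate (cyclic keto ester; racemic; present as its sodium enolate) | CCOC(=O)C1C(CCc2ccc(OC)cc2)CC(=O)CC1=O | intermediate (not isolated)
7 | 2-[2-(4-methoxyphenyl)ethyl]-4,6-dioxocyclohexane-1-carboxylic acid (keto acid; racemic) | OC(=O)C1C(CCc2ccc(OC)cc2)CC(=O)CC1=O | intermediate (not isolated)
8 | 5-[2-(4-methoxyphenyl)ethyl]cyclohexane-1,3-dione | COc1ccc(CCC2CC(=O)CC(=O)C2)cc1 | intermediate
9 | 4-methoxybenzaldehyde | COc1ccc(C=O)cc1 | starting material
10 | 2-[(4-methoxyphenyl)methylidene]-5-[2-(4-methoxyphenyl)ethyl]cyclohexane-1,3-dione (racemic with respect to the C5/alkylidene pair, which is lost later) | COc1ccc(CCC2CC(=O)C(=Cc3ccc(OC)cc3)C(=O)C2)cc1 | intermediate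
11 | 1-(bromomethyl)-3,5-dimethoxybenzene | COc1cc(CBr)cc(OC)c1 | starting material
12 | (1R,4R,5R)-4,7,7-trimethyl-6-thiabicyclo[3.2.1]octane (isothiocineole) | C[C@@H]1CC[C@@H]2C[C@H]1SC2(C)C | starting material
13 | (1R,4R,5R)-6-[(3,5-dimethoxyphenyl)methyl]-4,7,7-trimethyl-6-thiabicyclo[3.2.1]octan-6-ium trifluoromethanesulfonate (configuration at sulfur from alkylation on the open face, not written in the SMILES) | C[C@@H]1CC[C@@H]2C[C@H]1[S+](Cc1cc(OC)cc(OC)c1)C2(C)C.[O-]S(=O)(=O)C(F)(F)F | intermediate
14 | sulfonium ylide of 13, (3,5-dimethoxyphenyl)methylide | C[C@@H]1CC[C@@H]2C[C@H]1[S+]([CH-]c1cc(OC)cc(OC)c1)C2(C)C | intermediate (not isolated)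
15 | betaine: sulfonium 1,3-dionate from addition of 14 to 10, (R) at the sulfonium-bearing carbon, 4-methoxybenzylic carbon and ring C5 unspecified | C[C@@H]1CC[C@@H]2C[C@H]1[S+]([C@@H](c1cc(OC)cc(OC)c1)C(c1ccc(OC)cc1)C1=C([O-])CC(CCc3ccc(OC)cc3)CC1=O)C2(C)C | intermediate (not isolated)
16 | (1S,2S)-1-(3,5-dimethoxyphenyl)-2-(4-methoxyphenyl)-6-[2-(4-methoxyphenyl)ethyl]spiro[2.5]octane-4,8-dione (trans; C6 epimer mixture) | COc1ccc(CCC2CC(=O)C3(C(=O)C2)[C@H](c2ccc(OC)cc2)[C@H]3c2cc(OC)cc(OC)c2)cc1 | intermediate
17 | ring-opened zwitterion: 4-methoxybenzylic cation / 1,3-dionate, (S) at the 3,5-dimethoxybenzylic carbon | COc1ccc(CCC2CC(=O)C(=C([O-])C2)[C@H](c2cc(OC)cc(OC)c2)[CH+]c2ccc(OC)cc2)cc1 | intermediate (not isolated)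
18 | (2S,3S)-3-(3,5-dimethoxyphenyl)-2-(4-methoxyphenyl)-6-[2-(4-methoxyphenyl)ethyl]-3,5,6,7-tetrahydro-1-benzofuran-4(2H)-one (C6 epimer mixture) | COc1ccc(CCC2CC(=O)C3=C(C2)O[C@H](c2ccc(OC)cc2)[C@H]3c2cc(OC)cc(OC)c2)cc1 | intermediate
19 | (2S,3S)-3-(3,5-dimethoxyphenyl)-2-(4-methoxyphenyl)-6-[2-(4-methoxyphenyl)ethyl]-5-(phenylselanyl)-3,5,6,7-tetrahydro-1-benzofuran-4(2H)-one (C5/C6 isomer mixture) | COc1ccc(CCC2C([Se]c4ccccc4)C(=O)C3=C(C2)O[C@H](c2ccc(OC)cc2)[C@H]3c2cc(OC)cc(OC)c2)cc1 | intermediate (not isolated)
20 | (2S,3S)-3-(3,5-dimethoxyphenyl)-2-(4-methoxyphenyl)-6-[2-(4-methoxyphenyl)ethyl]-2,3-dihydro-1-benzofuran-4-ol | COc1ccc(CCc2cc(O)c3c(c2)O[C@H](c2ccc(OC)cc2)[C@H]3c2cc(OC)cc(OC)c2)cc1 | intermediate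
21 | 5-[(2S,3S)-4-hydroxy-2-(4-hydroxyphenyl)-6-[2-(4-hydroxyphenyl)ethyl]-2,3-dihydro-1-benzofuran-3-yl]benzene-1,3-diol | Oc1ccc(CCc2cc(O)c3c(c2)O[C@H](c2ccc(O)cc2)[C@H]3c2cc(O)cc(O)c2)cc1 | target

**Step count**

Total steps: 8. Longest linear sequence: 7 (steps 1, 2, 3, 5, 6, 7, 8; step 4 is a one-step branch).

**Steps most likely to fail**

Step 5. The betaine may close through oxygen instead of carbon (5-exo-tet O-alkylation to a regioisomeric dihydrofuran), and proton transfer in the ylide or betaine before ring closure may erode the configuration of the future C3. The fallback sets out from 8 and gives up reagent control in favour of resolution. Dione 8 is converted with PhI(OAc)2 and KOH in MeOH into its iodonium ylide, 2-(phenyl-λ3-iodanylidene)-5-[2-(4-methoxyphenyl)ethyl]cyclohexane-1,3-dione F1. Irradiation of this ylide with blue LEDs in CH2Cl2 in the presence of commercial (E)-3,4',5-trimethoxystilbene (COc1ccc(/C=C/c2cc(OC)cc(OC)c2)cc1) should transfer the dione carbene unit to the alkene and give the racemic trans-spirocyclopropane F2, which also bypasses 10. The conditions of step 6 should then lead through the racemic zwitterion F3 to the racemic trans-tetrahydrobenzofuranone F4, and those of step 7 through the racemic selenide F5 to the racemic phenol F6. This phenol is the first compound without the C6 stereocentre and is resolved by preparative chromatography on a chiral stationary phase; its (2S,3S)-enantiomer is 20, where the route is rejoined.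

Step 3. A second molecule of 8 may add to the alkylidene dione (2:1 adduct), and the product may undergo hydrolytic retro-Knoevenagel cleavage on isolation. The fallback sets out from 8 and stores the alkylidene dione in masked form. Three-component condensation of 8, 9 and 4-methylbenzenesulfinic acid in aqueous formic acid should give the crystalline sulfone adduct 3-hydroxy-2-[(4-methoxyphenyl)(4-methylbenzenesulfonyl)methyl]-5-[2-(4-methoxyphenyl)ethyl]cyclohex-2-en-1-one F7. Treatment of this adduct together with salt 13 and Cs2CO3 in MeCN should release 10 by sulfinate elimination only in the presence of ylide 14, which traps it through 15 to 16, where the route is rejoined.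

Step 6. The benzylic cation may lose the C3 proton (E1) to a vinyl dione that re-cyclises under acid with loss of the C3 configuration, and cis → trans equilibration at C2 may stay incomplete. The fallback sets out from 16, freed from its minor cis isomer, and replaces electrophilic by nucleophilic catalysis (organocatalytic Cloke–Wilson rearrangement). Catalytic DABCO in DMSO should open the activated cyclopropane by SN2 at the 4-methoxybenzylic carbon to the ammonium dionate zwitterion F8. Its dionate oxygen then displaces DABCO in a second SN2 (5-exo-tet). The double inversion is a net retention at C2 and no carbocation intervenes, so the trans-cyclopropane should give 18 directly, where the route is rejoined.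

Further compounds
F1 | step 5 | 2-(phenyl-λ3-iodanylidene)-5-[2-(4-methoxyphenyl)ethyl]cyclohexane-1,3-dione (iodonium ylide) | COc1ccc(CCC2CC(=O)C([I+]c3ccccc3)=C([O-])C2)cc1
F2 | step 5 | racemic trans-1-(3,5-dimethoxyphenyl)-2-(4-methoxyphenyl)-6-[2-(4-methoxyphenyl)ethyl]spiro[2.5]octane-4,8-dione (C6 epimer mixture) | COc1ccc(CCC2CC(=O)C3(C(=O)C2)C(c2ccc(OC)cc2)C3c2cc(OC)cc(OC)c2)cc1
F3 | step 5 | racemic ring-opened zwitterion (4-methoxybenzylic cation / 1,3-dionate) | COc1ccc(CCC2CC(=O)C(=C([O-])C2)C(c2cc(OC)cc(OC)c2)[CH+]c2ccc(OC)cc2)cc1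
F4 | step 5 | racemic trans-3-(3,5-dimethoxyphenyl)-2-(4-methoxyphenyl)-6-[2-(4-methoxyphenyl)ethyl]-3,5,6,7-tetrahydro-1-benzofuran-4(2H)-one | COc1ccc(CCC2CC(=O)C3=C(C2)OC(c2ccc(OC)cc2)C3c2cc(OC)cc(OC)c2)cc1
F5 | step 5 | racemic trans-3-(3,5-dimethoxyphenyl)-2-(4-methoxyphenyl)-6-[2-(4-methoxyphenyl)ethyl]-5-(phenylselanyl)-3,5,6,7-tetrahydro-1-benzofuran-4(2H)-one | COc1ccc(CCC2C([Se]c4ccccc4)C(=O)C3=C(C2)OC(c2ccc(OC)cc2)C3c2cc(OC)cc(OC)c2)cc1
F6 | step 5 | racemic trans-3-(3,5-dimethoxyphenyl)-2-(4-methoxyphenyl)-6-[2-(4-methoxyphenyl)ethyl]-2,3-dihydro-1-benzofuran-4-ol | COc1ccc(CCc2cc(O)c3c(c2)OC(c2ccc(OC)cc2)C3c2cc(OC)cc(OC)c2)cc1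
F7 | step 3 | 3-hydroxy-2-[(4-methoxyphenyl)(4-methylbenzenesulfonyl)methyl]-5-[2-(4-methoxyphenyl)ethyl]cyclohex-2-en-1-one | COc1ccc(CCC2CC(O)=C(C(c3ccc(OC)cc3)S(=O)(=O)c3ccc(C)cc3)C(=O)C2)cc1
F8 | step 6 | 1-[(1R,2S)-2-(3,5-dimethoxyphenyl)-1-(4-methoxyphenyl)-2-{4-[2-(4-methoxyphenyl)ethyl]-2-oxido-6-oxocyclohex-1-en-1-yl}ethyl]-4-aza-1-azoniabicyclo[2.2.2]octane (ammonium dionate zwitterion) | COc1ccc(CCC2CC(=O)C(=C([O-])C2)[C@H](c2cc(OC)cc(OC)c2)[C@H](c2ccc(OC)cc2)[N+]23CCN(CC2)CC3)cc1
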